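The route rests on cutting ring A out of the naphthazarin at C4a–C5 and C8–C8a. The key step exploits that ring A (C4a, C5 to C8, C8a) with its peri oxygens on C5 and C8 is a 1,4-dioxygenated four-carbon unit, and that the target is the bis-enol of a 4a,8a-dihydro-1,4,5,8-tetraone. One [4+2] cycloaddition of (1E,3E)-1,4-bis(trimethylsilyloxy)buta-1,3-diene to the unsubstituted double bond of a benzoquinone (its carbons become C4a and C8a) forms both bonds and closes ring A. The dienophile is the (R)-configured 2-substituted 1,4-benzoquinone that already carries C1' with the complete 3-methylbut-2-enoate; afterwards only desilylation, carbinol oxidation and enolisation remain.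

Key step: step 8

Remark: atom numbers follow the naphthalene numbering of the target (side chain on C2, carbinol carbon C1'). The target is drawn as its 1,4-quinone tautomer, which equilibrates rapidly with the 5,8-quinone form of the same compound. Adduct 16 is expected as two facial diastereomers that converge later; one is drawn.

Step 1
Reactants: 1 4-methylpent-3-enoic acid
Product: 3 N-methoxy-N,4-dimethylpent-3-enamide, via acyl imidazolide 2 (not isolated)
Conditions: 1,1'-carbonyldiimidazole, CH2Cl2, 0 °C to rt; then MeNH(OMe)·HCl, rt
Reagents that add atoms: N,O-dimethylhydroxylamine hydrochloride, CNOC.Cl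
Why: Weinreb amide formation by carbonyldiimidazole coupling, in which the acid is converted into acyl imidazolide 2 with loss of CO2 and then acylates the hydroxylamine, the nearly neutral medium keeping the β,γ-double bond out of conjugation.

Step 2
Reactants: 4 2-bromo-1,4-dimethoxybenzene; 3 N-methoxy-N,4-dimethylpent-3-enamide
Product: 7 1-(2,5-dimethoxyphenyl)-4-methylpent-3-en-1-one, via 2,5-dimethoxyphenyllithium 5 (not isolated), via lithium hemiaminal adduct 6 (not isolated)
Conditions: n-BuLi, THF, −78 °C; then 3, −78 to 0 °C; 1 M HCl, 0 °C
Reagents that add atoms: none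
Why: Weinreb ketone synthesis after bromine–lithium exchange, in which aryllithium 5 adds once to the amide to give the chelated tetrahedral adduct 6 that releases the ketone only on acidic quench, so that over-addition is excluded and the β,γ-unsaturated ketone never meets base.

Step 3
Reactants: 7 1-(2,5-dimethoxyphenyl)-4-methylpent-3-en-1-one
Product: 9 (1R)-1-(2,5-dimethoxyphenyl)-4-methylpent-3-en-1-ol, via chloroborinate ester 8 (not isolated)
Conditions: (+)-B-chlorodiisopinocampheylborane, THF, −25 °C; then HN(CH2CH2OH)2, Et2O, rt
Reagents that add atoms: none
Why: Brown asymmetric reduction, in which β-hydride transfer from an isopinocampheyl group through a six-membered boat-like transition state keeps the aryl group away from the pinane C2 methyl, so that the reagent made from (−)-α-pinene should set C1' as (R) (the sense known for aryl alkyl ketones), while the isolated trisubstituted alkene is inert to this borane.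

Step 4
Reactants: 9 (1R)-1-(2,5-dimethoxyphenyl)-4-methylpent-3-en-1-ol; 10 3-methylbut-2-enoyl chloride
Product: 11 (1R)-1-(2,5-dimethoxyphenyl)-4-methylpent-3-enyl 3-methylbut-2-enoate
Conditions: pyridine, DMAP (catalytic), CH2Cl2, 0 °C to rt
Reagents that add atoms: none
Why: DMAP-catalysed O-acylation with an acid chloride takes place at oxygen with retention at C1', and the weak base pyridine should not divert the acid chloride into a vinylketene and hence a deconjugated ester.

Step 5
Reactants: 11 (1R)-1-(2,5-dimethoxyphenyl)-4-methylpent-3-enyl 3-methylbut-2-enoate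
Product: 12 (R)-2-[4-methyl-1-(3-methylbut-2-enoyloxy)pent-3-enyl]-1,4-benzoquinone
Conditions: (NH4)2Ce(NO3)6, MeCN/H2O, 0 °C
Reagents that add atoms: water, O
Why: Oxidative demethylation of a 1,4-dimethoxyarene to the para-quinone by two one-electron oxidations with tetravalent cerium and ipso attack of water, a fast reaction at 0 °C that should spare the isolated trisubstituted alkene and the ester and does not involve C1'.

Step 6
Reactants: 13 2,5-dimethoxytetrahydrofuran
Product: 14 butanedial (succinaldehyde)
Conditions: H2O, 90 °C, MeOH distilled off; extraction with CH2Cl2, short-path distillation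
Reagents that add atoms: water, O
Why: Acetal hydrolysis of the cyclic bis-acetal is driven to the dialdehyde by distilling out methanol, and the product is used at once because it oligomerises on storage.

Step 7
Reactants: 14 butanedial
Product: 15 (1E,3E)-1,4-bis(trimethylsilyloxy)buta-1,3-diene
Conditions: Me3SiCl, Et3N, ZnCl2 (catalytic), toluene, rt to 40 °C; filtration, distillation under reduced pressure
Reagents that add atoms: chlorotrimethylsilane, C[Si](C)(C)Cl
Why: Double silyl enol ether formation under soft enolisation should give the conjugated bis(silyl enol ether) as a mixture of geometric isomers, of which only the (1E,3E) isomer can reach the s-cis conformation, so the distilled mixture is assayed for that isomer and used in excess.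

Step 8
Reactants: 12 (R)-2-[4-methyl-1-(3-methylbut-2-enoyloxy)pent-3-enyl]-1,4-benzoquinone; 15 (1E,3E)-1,4-bis(trimethylsilyloxy)buta-1,3-diene
Product: 16 all-cis endo adduct 2-[(1R)-4-methyl-1-(3-methylbut-2-enoyloxy)pent-3-enyl]-5,8-bis(trimethylsilyloxy)-4a,5,8,8a-tetrahydronaphthalene-1,4-dione
Conditions: 15 (1.5 equiv of the E,E isomer), toluene, 0 °C to rt, N2, dark; volatiles removed in vacuo, no chromatography
Reagents that add atoms: none
Why: Concerted thermal [4+2] cycloaddition with normal electron demand, in which the HOMO of the doubly donor-substituted diene meets the LUMO of the quinone; the closest known type is the Diels–Alder reaction of alkylbenzoquinones with 1-silyloxy- and 1,4-dioxygenated buta-1,3-dienes. Ring A closes as a cyclohexene by intermolecular [4+2] annulation, C4a–C5 and C8–C8a being formed in the same event, suprafacially on both partners. C5 and C8 are set cis to each other by the (1E,3E) geometry of the diene, C4a and C8a are set cis by the ring-constrained cis geometry of the quinone double bond, and the endo transition state (overlap of the diene with the quinone carbonyls) puts both silyloxy groups on the face of the C4 and C1 carbonyl carbons, which gives the all-cis relationship. The diene may add to either face of the quinone with respect to C1', and the two diastereomers need not be separated because C4a, C5, C8 and C8a all become trigonal in step 9. The selectivity that the step needs is site selectivity between the two quinone double bonds, and it is secured by the branched C1' substituent, which makes the substituted double bond trisubstituted, shielded and less electron-poor, so that bond formation there (to a quaternary carbon) should not compete; regiochemistry does not arise with a symmetrical diene. Neutral conditions, excess diene and isolation by evaporation only are chosen so that 16 neither enolises nor loses trimethylsilanol before step 9.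

Step 9
Reactants: 16 all-cis endo adduct
Product: 19 [(1R)-1-(5,8-dihydroxy-1,4-dioxonaphthalen-2-yl)-4-methylpent-3-enyl] 3-methylbut-2-enoate (target), via diol 17 (not isolated), via tetraone 18 (not isolated)
Conditions: PPTS (catalytic), MeOH, 0 °C; evaporate; Dess–Martin periodinane, CH2Cl2, 0 °C to rt; aqueous Na2S2O3 work-up
Reagents that add atoms: none
Why: Acid-catalysed methanolysis of the two trimethylsilyl ethers is too mild to enolise the enedione, Dess–Martin oxidation then converts both allylic β-hydroxy ketone carbinols into ketones, and the resulting tetraone 18 undergoes two keto–enol tautomerisations driven by aromatisation of ring A, which erases the four ring stereocentres and leaves the ester and C1' untouched.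

Compound list
1 | 4-methylpent-3-enoic acid | CC(C)=CCC(O)=O | starting material
2 | 1-(imidazol-1-yl)-4-methylpent-3-en-1-one (acyl imidazolide) | CC(C)=CCC(=O)n1ccnc1 | intermediate
3 | N-methoxy-N,4-dimethylpent-3-enamide | CC(C)=CCC(=O)N(C)OC | intermediate
4 | 2-bromo-1,4-dimethoxybenzene | COc1ccc(OC)c(Br)c1 | starting material
5 | 2,5-dimethoxyphenyllithium | [Li]c1cc(OC)ccc1OC | intermediate
6 | lithium 1-(2,5-dimethoxyphenyl)-1-[methoxy(methyl)amino]-4-methylpent-3-en-1-olate | CC(C)=CCC(O[Li])(N(C)OC)c1cc(OC)ccc1OC | intermediate
7 | 1-(2,5-dimethoxyphenyl)-4-methylpent-3-en-1-one | CC(C)=CCC(=O)c1cc(OC)ccc1OC | intermediate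
8 | chloro{[(1R)-1-(2,5-dimethoxyphenyl)-4-methylpent-3-enyl]oxy}[(1S,2R,3S,5S)-2,6,6-trimethylbicyclo[3.1.1]heptan-3-yl]borane | CC(C)=CC[C@@H](OB(Cl)[C@H]1C[C@H]2C[C@H](C2(C)C)[C@@H]1C)c1cc(OC)ccc1OC | intermediate
9 | (1R)-1-(2,5-dimethoxyphenyl)-4-methylpent-3-en-1-ol | CC(C)=CC[C@@H](O)c1cc(OC)ccc1OC | intermediate
10 | 3-methylbut-2-enoyl chloride | CC(C)=CC(Cl)=O | starting material
11 | (1R)-1-(2,5-dimethoxyphenyl)-4-methylpent-3-enyl 3-methylbut-2-enoate | CC(C)=CC[C@@H](OC(=O)C=C(C)C)c1cc(OC)ccc1OC | intermediate
12 | (R)-2-[4-methyl-1-(3-methylbut-2-enoyloxy)pent-3-enyl]-1,4-benzoquinone | CC(C)=CC[C@@H](OC(=O)C=C(C)C)C1=CC(=O)C=CC1=O | intermediate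
13 | 2,5-dimethoxytetrahydrofuran (cis/trans mixture) | COC1CCC(OC)O1 | starting material
14 | butanedial (succinaldehyde) | O=CCCC=O | intermediate
15 | (1E,3E)-1,4-bis(trimethylsilyloxy)buta-1,3-diene | C[Si](C)(C)O/C=C/C=C/O[Si](C)(C)C | intermediate
16 | 2-[(1R)-4-methyl-1-(3-methylbut-2-enoyloxy)pent-3-enyl]-5,8-bis(trimethylsilyloxy)-4a,5,8,8a-tetrahydronaphthalene-1,4-dione, cis ring fusion, both silyloxy groups cis to the C1 and C4 carbonyl carbons (one of two facial isomers) | CC(C)=CC[C@@H](OC(=O)C=C(C)C)C1=CC(=O)[C@H]2[C@@H](O[Si](C)(C)C)C=C[C@@H](O[Si](C)(C)C)[C@H]2C1=O | intermediate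
17 | 5,8-dihydroxy-2-[(1R)-4-methyl-1-(3-methylbut-2-enoyloxy)pent-3-enyl]-4a,5,8,8a-tetrahydronaphthalene-1,4-dione, all-cis as in 16 | CC(C)=CC[C@@H](OC(=O)C=C(C)C)C1=CC(=O)[C@H]2[C@@H](O)C=C[C@@H](O)[C@H]2C1=O | intermediate
18 | 2-[(1R)-4-methyl-1-(3-methylbut-2-enoyloxy)pent-3-enyl]-4a,8a-dihydronaphthalene-1,4,5,8-tetraone, cis-fused | CC(C)=CC[C@@H](OC(=O)C=C(C)C)C1=CC(=O)[C@H]2C(=O)C=CC(=O)[C@H]2C1=O | intermediate
19 | [(1R)-1-(5,8-dihydroxy-1,4-dioxonaphthalen-2-yl)-4-methylpent-3-enyl] 3-methylbut-2-enoate | CC(C)=CC[C@@H](OC(=O)C=C(C)C)C1=CC(=O)c2c(O)ccc(O)c2C1=O | target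

Total step count: 9. Longest linear sequence: 7 steps (steps 1, 2, 3, 4, 5, 8, 9); the diene branch (steps 6, 7) joins at step 8.

Steps most likely to fail

Step 9. Once the silyl groups are off, water may be lost from the β-hydroxy ketones (enolisation at C4a or C8a, then expulsion of the C5 or C8 hydroxyl) faster than the carbinols are oxidised. Ring A would then aromatise with a peri oxygen missing, and a hydroquinone-type enol of ring B could expel the C1' carboxylate. The fallback sets out from 16 and does not unmask the diol as a separate stage. The silyl ethers are oxidised as such with CrO3/H2SO4 in acetone at 0 °C (Jones oxidation, titrated to a persisting orange colour), so each carbinol is oxidised as it is released. This is the established way from silyloxydiene–quinone adducts to peri-hydroxyquinones. Tetraone 18 forms in the flask and enolises, so the route is rejoined at 19. It makes no compound outside the compound list (F0).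

Step 8. The cycloaddition may stall because only the E,E isomer of a hydrolytically fragile diene is competent. Loss of trimethylsilanol from the adduct and hydrogen transfer from the enolised adduct to unreacted quinone are possible follow-up processes. The fallback sets out from 12 and annulates ring A at the ketone oxidation level with a diene that is locked s-cis. Succinic anhydride F1 is bis-silylated (Me3SiCl, Et3N, catalytic ZnCl2, MeCN) to 2,5-bis(trimethylsilyloxy)furan F2. Its [4+2] addition to the same unsubstituted double bond of 12 (CH2Cl2, −20 °C to rt) forms the same two bonds and should give the 5,8-epoxy-bridged bis(silyl ketal) adduct F3. PPTS in MeOH opens the bridge to tetraone 18, where the route is rejoined just before the enolisation to 19. Neither diene geometry nor a carbinol oxidation is involved.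

Step 7. The dialdehyde may oligomerise or undergo aldol reactions before it is silylated, and silylation under equilibrating conditions may favour Z enol ethers, so that too little (1E,3E) diene is delivered. The fallback takes the geometry from a precursor in which it is already fixed. It starts outside the route, replacing 13 and 14, with purchased (1E,3E)-buta-1,3-diene-1,4-diyl diacetate F4. This is cleaved with MeLi (4 equiv, 1,2-dimethoxyethane, −20 °C; enol acetate cleavage with retention of enolate geometry) to dilithium (1E,3E)-buta-1,3-diene-1,4-diolate F5. O-Silylation of F5 with Me3SiCl and distillation brings the route back at 15.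

Further compounds
F0 | step 9 | none | none
F1 | step 8 | succinic anhydride (purchased) | O=C1CCC(=O)O1
F2 | step 8 | 2,5-bis(trimethylsilyloxy)furan | C[Si](C)(C)Oc1ccc(O[Si](C)(C)C)o1
F3 | step 8 | 2-[(1R)-4-methyl-1-(3-methylbut-2-enoyloxy)pent-3-enyl]-5,8-bis(trimethylsilyloxy)-4a,5,8,8a-tetrahydro-5,8-epoxynaphthalene-1,4-dione | CC(C)=CC[C@@H](OC(=O)C=C(C)C)C1=CC(=O)C2C(C1=O)C1(O[Si](C)(C)C)C=CC2(O[Si](C)(C)C)O1
F4 | step 7 | (1E,3E)-buta-1,3-diene-1,4-diyl diacetate (purchased) | CC(=O)O/C=C/C=C/OC(C)=O
F5 | step 7 | dilithium (1E,3E)-buta-1,3-diene-1,4-diolate | [Li]O/C=C/C=C/O[Li]
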